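**Assumption (remark on the chemistry):** the SMILES contains no stereocentre and no E/Z-stereogenic alkene. Ring B is symmetric about the C2–C1' axis, so there is no stereogenic axis either. The target is achiral, and the demand for a single enantiomer is met by constitution alone. Abbreviations: prenyl = 3-methylbut-2-en-1-yl; TIPS = triisopropylsilyl.

## Structural features

The target is a 2-arylbenzofuran: a furan ring (O1, C2, C3, C3a, C7a) is fused to benzo ring A (C3a, C4–C7, C7a) and joined through the C2–C1' bond to phenyl ring B (C1'–C6'). Ring A carries OH at C4 and C6 and, at C7, a 1,1-dimethylallyl (reverse prenyl) group whose quaternary carbon is wedged between C6–OH and the ring-fusion carbon C7a that bears O1. Ring B carries OH at C3' and C5' and normal prenyl groups at C2' and C6', so the C2–C1' bond has two ortho substituents on one side. There is no stereocentre and no stereogenic axis, so the molecule is achiral. The fragile points are four free phenols on very electron-rich rings (air, base) and three ortho-allylphenol units (C6–OH/C7, C3'–OH/C2', C5'–OH/C6') that close to chromans or dihydrofurans with acid. The real difficulty is placing three C5 units, in two constitutional forms, at C7, C2' and C6' while the more accessible or more nucleophilic carbons C4', C5 and C3 stay free, together with the crowding this creates around C7 and the C2–C1' bond. The key step exploits the fact that each of these carbons stands in a sigmatropic relation to a phenol oxygen: C7 is ortho to O6, whose para carbon is the blocked ring-fusion carbon C3a, whereas C6' is para to O3' and C2' is para to O5', both open CH positions. An O-prenyl group on O6 can therefore make only one [3,3] shift and arrives inverted, while one on O3' or O5' can make two and arrives in the normal form, which is exactly the pattern of the target.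

## Logic of the disconnections

**20 ⇒ 19.** The O4–Si bond is cut. O4 is the only phenol oxygen that must never carry a C5 unit, because a prenyl group on O4 would travel towards C5 or C7. It is therefore masked throughout and released last. The gain is small, but the release is a neutral fluoride step. The demand on the forward step is cleavage without strong acid or unbuffered base, since 20 holds three ortho-allylphenol units.

**19 ⇒ 11 (key disconnection).** Three C–C bonds are cut: C7–C(quaternary), C2'–CH2 and C6'–CH2. The three C5 units go back to O6, O5' and O3' as identical prenyl ethers.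
- In one sentence: a single thermal operation on the tris(prenyl ether) 11 moves all three C5 units from oxygen to carbon, by one ortho-Claisen shift on ring A and two Claisen–Cope relays on ring B. This sentence does not fit the route usually drawn first, which closes the furan ring between two pre-prenylated halves.
- The gain is large. All three regiochemical problems and the reverse/normal distinction are settled together. Ring B becomes a plain symmetric 3,5-dialkoxyphenyl group, the C2–C1' bond loses both ortho substituents, and every C5 unit comes from the same reagent.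
- The demands are threefold: C7 must be chosen over C5 on ring A, the Cope shift must outrun enolisation in the ring-B dienones 14 and 17, and O4 must be inert.

**11 ⇒ 6 + 8.** The C2–C1' bond is cut. After the key disconnection this is an unhindered heteroaryl–aryl bond, so it can be formed by the mildest cross-coupling. The cut splits the molecule into two fragments of similar size. The demand is metalation of 6 at C2 only, via 9 and 10, and a catalyst that leaves the allyl aryl ethers alone.

**8 ⇒ 7 + 2.** The two equivalent O–CH2 bonds are cut. Symmetry makes this a single operation with no selectivity issue. The demand is O- rather than C-alkylation.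

**6 ⇒ 4 (via 5).** The C2=C3 double bond is traced back to a C3 ketone: C3–H is exchanged for C3=O and C2 becomes CH2. The carbonyl group is brought in retrosynthetically because it is the only element that makes O4 and O6 different. The demand is a reduction and dehydration mild enough for a prenyl ether and an aryl silyl ether.

**4 ⇒ 3 ⇒ 1 + 2.** The O4–Si bond and then the O6–CH2 bond are cut. In 1 the C3 carbonyl hydrogen-bonds and shields O4–H and leaves O6–H free, so the two phenols can be addressed one after the other. The demand is mono-alkylation at O6 without alkylation at O4, C2, C5 or C7.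

## Other disconnections considered

**Alternative 1:** (the first that comes to mind) Cut C3–C3a and O1–C2 of the furan ring.
- Forward step: Sonogashira coupling of the iodophenol A1 with the arylacetylene A2, 5-endo-dig closure to the tetra-MOM ether A3, and acid deprotection.
- Strategy: this plan builds the easiest part of the molecule in its key step and leaves the real difficulty to the fragments.
- A2: it already has the full 2,6-diprenyl-3,5-dioxy pattern. Directed metalation of a 3,5-dialkoxyarene goes to the carbon between the two oxygens, not to the two carbons that are needed.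
- A1: it needs its own Claisen sequence plus a regioselective iodination.
- Coupling and end game: the coupling joins an alkyne flanked by two prenyl groups to an iodide flanked by two oxygens. The final acetal cleavage brings acid to three ortho-allylphenol units. The chosen plan needs fewer steps and forms the crowded positions intramolecularly.

**Alternative 2:** Cut O1–C2 only, copying the presumed origin of 2-arylbenzofurans from stilbenes.
- Forward step: oxidative cyclisation (hypervalent iodine or a quinone oxidant) of the fully prenylated (E)-2-hydroxystilbene A4.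
- Site of closure: ring A of A4 has two non-equivalent ortho phenols. The hindered one next to the 1,1-dimethylallyl group must close, while closure through the free one would give the 5-substituted isomer A5.
- Chemoselectivity: the oxidant also meets two free resorcinol rings and three alkenes, and the styrene is twisted out of conjugation by the two ortho prenyl groups.
- Economy: A4 is no easier to prenylate than the target, so nothing is gained in simplicity.

**Alternative 3:** Cut ring B itself (C3'–C2' and C5'–C6', with C4' and C5' coming from an alkyne).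
- Forward step: Danheiser-type benzannulation. Heating cyclobutenone A6 with the silyloxyacetylene A7 triggers 4π opening to a vinylketene, [2+2] addition, a second 4π opening and 6π closure, giving the resorcinol monoether A8.
- Merit: the substituent pattern of ring B would follow from the mechanism, and no hindered biaryl coupling would be needed.
- Weakness: A6, a trisubstituted cyclobutenone with two prenyl groups and a heteroaryl group, is at least as hard to make regioselectively as ring B. Its own [2+2] precursor, an unsymmetrical internal alkyne plus an alkylketene, offers no control. C7 would still need a separate solution, so the step count is clearly higher.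

Key step: step 6

## Route

**Step 1**
Reactants: 1 4,6-dihydroxybenzofuran-3(2H)-one; 2 prenyl bromide (1-bromo-3-methylbut-2-ene)
Product: 3 4-hydroxy-6-(prenyloxy)benzofuran-3(2H)-one
Conditions: 2 (1.05 equiv), K2CO3 (1.1 equiv), acetone, 0 °C to rt
Reagents that add atoms: prenyl bromide 2, CC(C)=CCBr
Why: Williamson ether synthesis on the free and more acidic phenol: C6–OH is para-conjugated with the C3 carbonyl and unhindered, whereas C4–OH is hydrogen-bonded to that carbonyl and peri-shielded, the pattern by which 5,7-dihydroxychromones and 2,4-dihydroxyaryl ketones are alkylated at the remote OH only. One equivalent of a weak base leaves the C2 methylene un-ionised.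

**Step 2**
Reactants: 3 4-hydroxy-6-(prenyloxy)benzofuran-3(2H)-one
Product: 4 6-(prenyloxy)-4-(triisopropylsilyloxy)benzofuran-3(2H)-one
Conditions: TIPSCl, imidazole, DMAP (cat.), DMF, 40 °C
Reagents that add atoms: triisopropylsilyl chloride, CC(C)[Si](Cl)(C(C)C)C(C)C
Why: Standard silylation of a phenol with a silyl chloride and imidazole, conditions that do not enolise the ketone. The TIPS ether removes the only acidic proton before the metalation of step 5, is inert to prolonged heating, and shields C5 in step 6.

**Step 3**
Reactants: 4 6-(prenyloxy)-4-(triisopropylsilyloxy)benzofuran-3(2H)-one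
Product: 6 6-(prenyloxy)-4-(triisopropylsilyloxy)benzofuran, via benzylic alcohol 5 (not isolated)
Conditions: NaBH4, THF/MeOH, 0 °C; then 1 M aq. HCl, THF, rt
Reagents that add atoms: none
Why: Hydride reduction of a benzofuran-3(2H)-one followed by acid-induced dehydration, the usual passage from 3-coumaranones to benzofurans. Alcohol 5 is benzylic with ortho and para oxygen donors, so it ionises in dilute acid at room temperature and loses a C2 proton to give the aromatic furan, mild enough for the prenyl ether and the aryl TIPS ether; the racemic stereocentre of 5 disappears.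

**Step 4**
Reactants: 7 5-bromoresorcinol (5-bromobenzene-1,3-diol); 2 prenyl bromide
Product: 8 1-bromo-3,5-bis(prenyloxy)benzene
Conditions: 2 (2.3 equiv), K2CO3, DMF, rt
Reagents that add atoms: prenyl bromide 2, CC(C)=CCBr
Why: Double Williamson ether synthesis on two equivalent phenols. A resorcinol deactivated by bromine is alkylated at oxygen, not carbon, by an allylic bromide with K2CO3 in a dipolar aprotic solvent.

**Step 5**
Reactants: 6 6-(prenyloxy)-4-(triisopropylsilyloxy)benzofuran; 8 1-bromo-3,5-bis(prenyloxy)benzene
Product: 11 2-[3,5-bis(prenyloxy)phenyl]-6-(prenyloxy)-4-(triisopropylsilyloxy)benzofuran, via 2-lithiobenzofuran 9 (not isolated), via 2-benzofuranylzinc chloride 10 (not isolated)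
Conditions: n-BuLi, THF, −78 °C; ZnCl2, −78 °C to rt; 8, Pd2(dba)3 (1 mol %), SPhos (4 mol %), THF, 40 °C
Reagents that add atoms: n-butyllithium, [Li]CCCC (Li held in 9 only); zinc chloride, Cl[Zn]Cl (ZnCl held in 10 only)
Why: C2–H is the most acidic C–H bond of a benzofuran and is removed by n-BuLi at −78 °C faster than the allylic OCH2 or the ring C–H bonds; transmetalation to zinc gives a mild nucleophile for a Negishi coupling. Neither partner has an ortho substituent at this stage, so the C2–C1' bond should form at 40 °C with a fast biarylphosphine catalyst, where oxidative addition to C–Br outruns ionisation of the trisubstituted allyl aryl ethers.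

**Step 6**
Reactants: 11 2-[3,5-bis(prenyloxy)phenyl]-6-(prenyloxy)-4-(triisopropylsilyloxy)benzofuran
Product: 19 5-[6-hydroxy-7-(2-methylbut-3-en-2-yl)-4-(triisopropylsilyloxy)benzofuran-2-yl]-4,6-diprenylbenzene-1,3-diol, via ring-A ortho-dienone 12 (not isolated), via ring-A phenol 13 (not isolated), via first ring-B ortho-dienone 14 (not isolated), via first ring-B para-dienone 15 (not isolated), via mono-C-prenyl phenol 16 (not isolated), via second ring-B ortho-dienone 17 (not isolated), via second ring-B para-dienone 18 (not isolated)
Conditions: PhNEt2 (degassed, 0.02 M), 205 °C, sealed vessel, Ar; solvent removed by short-path distillation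
Reagents that add atoms: none
Why: Each aryl prenyl ether undergoes a thermal aromatic Claisen rearrangement, a concerted [3,3] shift through a six-membered transition state that joins the CMe2 terminus to an ortho carbon and gives an ortho-dienone. On ring A the shift from O6 goes to C7 (12) because it uses the C6=C7 bond and leaves C3a=C7a, hence the furan sextet, intact, whereas a shift to C5 would break that sextet and must also pass the OTIPS group; this is the bond fixation that sends 2-naphthyl allyl ethers to C1. The carbon para to O6 is the ring-fusion carbon C3a, so a further Cope shift from 12 could only give a non-enolisable dienone that reverts, and 12 leaves solely by enolisation to 13 with the 1,1-dimethylallyl group in place. On ring B the carbons para to O3' and O5' (C6' and C2') are open CH positions, so the ortho-dienones 14 and 17 relieve the strain of their quaternary-to-tertiary C–C bond by a Cope shift to the para-dienones 15 and 18, which enolise to 16 and 19; the double inversion gives normal prenyl groups, and the closest known reaction type is the para-Claisen–Cope rearrangement by which O-prenyl ethers of phloroacetophenones and 5-O-prenylflavanones are turned into C-prenylphenols. The first shift on ring B may go to either ortho carbon (14 and 17 are drawn for C4'), because both ortho-dienones pass the allyl group to the same para carbon, so the site of the final C–C bond does not depend on ortho selectivity. The selectivity that the step needs is therefore Cope shift before enolisation in 14 and 17: the Cope shift is unimolecular and enolisation needs a proton carrier, so high dilution in an aprotic medium favours the former, and a first shift onto the already substituted C6' cannot enolise at all. No ring is closed and no lasting stereocentre is formed, since the sp3 ring carbons of 12, 14, 15, 17 and 18 are racemic and become sp2 again on enolisation. The weakly basic solvent prevents acid-induced closure of the new ortho-prenylphenols to chromans, the aryl TIPS ether is inert to heat, and the order of the three events, written here with ring A first, has no influence on the product.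

**Step 7**
Reactants: 19 5-[6-hydroxy-7-(2-methylbut-3-en-2-yl)-4-(triisopropylsilyloxy)benzofuran-2-yl]-4,6-diprenylbenzene-1,3-diol
Product: 20 2-[3,5-dihydroxy-2,6-diprenylphenyl]-7-(2-methylbut-3-en-2-yl)benzofuran-4,6-diol (target)
Conditions: TBAF (1.1 equiv), AcOH (1.1 equiv), THF, 0 °C, Ar
Reagents that add atoms: none
Why: Fluoride cleavage of an aryl silyl ether, driven by the strength of the Si–F bond. Buffering with acetic acid keeps the electron-rich phenols protonated, and no acid strong enough to close the ortho-allylphenol units is present.

## Compound list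

In the names of 14–18, Bf* stands for the 6-hydroxy-7-(2-methylbut-3-en-2-yl)-4-(TIPS-oxy)benzofuran-2-yl group.

1 | 4,6-dihydroxybenzofuran-3(2H)-one | O=C1COc2cc(O)cc(O)c12 | starting material
2 | prenyl bromide (1-bromo-3-methylbut-2-ene) | CC(C)=CCBr | starting material
3 | 4-hydroxy-6-(prenyloxy)benzofuran-3(2H)-one | O=C1COc2cc(OCC=C(C)C)cc(O)c12 | intermediate
4 | 6-(prenyloxy)-4-(triisopropylsilyloxy)benzofuran-3(2H)-one | O=C1COc2cc(OCC=C(C)C)cc(O[Si](C(C)C)(C(C)C)C(C)C)c12 | intermediate
5 | 6-(prenyloxy)-4-(triisopropylsilyloxy)-2,3-dihydrobenzofuran-3-ol (racemic, not isolated) | OC1COc2cc(OCC=C(C)C)cc(O[Si](C(C)C)(C(C)C)C(C)C)c12 | intermediate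
6 | 6-(prenyloxy)-4-(triisopropylsilyloxy)benzofuran | CC(C)=CCOc1cc(O[Si](C(C)C)(C(C)C)C(C)C)c2ccoc2c1 | intermediate
7 | 5-bromoresorcinol | Oc1cc(O)cc(Br)c1 | starting material
8 | 1-bromo-3,5-bis(prenyloxy)benzene | CC(C)=CCOc1cc(Br)cc(OCC=C(C)C)c1 | intermediate
9 | 2-lithio-6-(prenyloxy)-4-(triisopropylsilyloxy)benzofuran (not isolated) | [Li]c1cc2c(O[Si](C(C)C)(C(C)C)C(C)C)cc(OCC=C(C)C)cc2o1 | intermediate
10 | [6-(prenyloxy)-4-(triisopropylsilyloxy)benzofuran-2-yl]zinc chloride (not isolated) | Cl[Zn]c1cc2c(O[Si](C(C)C)(C(C)C)C(C)C)cc(OCC=C(C)C)cc2o1 | intermediate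
11 | 2-[3,5-bis(prenyloxy)phenyl]-6-(prenyloxy)-4-(triisopropylsilyloxy)benzofuran | CC(C)=CCOc1cc(OCC=C(C)C)cc(-c2cc3c(O[Si](C(C)C)(C(C)C)C(C)C)cc(OCC=C(C)C)cc3o2)c1 | intermediate
12 | 2-[3,5-bis(prenyloxy)phenyl]-7-(2-methylbut-3-en-2-yl)-4-(triisopropylsilyloxy)benzofuran-6(7H)-one (racemic, not isolated) | C=CC(C)(C)C1C(=O)C=C(O[Si](C(C)C)(C(C)C)C(C)C)c2cc(-c3cc(OCC=C(C)C)cc(OCC=C(C)C)c3)oc12 | intermediate
13 | 2-[3,5-bis(prenyloxy)phenyl]-7-(2-methylbut-3-en-2-yl)-4-(triisopropylsilyloxy)benzofuran-6-ol (not isolated) | C=CC(C)(C)c1c(O)cc(O[Si](C(C)C)(C(C)C)C(C)C)c2cc(-c3cc(OCC=C(C)C)cc(OCC=C(C)C)c3)oc12 | intermediate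
14 | 3-(Bf*)-6-(2-methylbut-3-en-2-yl)-5-(prenyloxy)cyclohexa-2,4-dien-1-one (racemic, not isolated) | O=C1C=C(c2cc3c(O[Si](C(C)C)(C(C)C)C(C)C)cc(O)c(C(C)(C)C=C)c3o2)C=C(OCC=C(C)C)C1C(C)(C)C=C | intermediate
15 | 5-(Bf*)-4-prenyl-3-(prenyloxy)cyclohexa-2,5-dien-1-one (racemic, not isolated) | O=C1C=C(OCC=C(C)C)C(CC=C(C)C)C(c2cc3c(O[Si](C(C)C)(C(C)C)C(C)C)cc(O)c(C(C)(C)C=C)c3o2)=C1 | intermediate
16 | 3-(Bf*)-4-prenyl-5-(prenyloxy)phenol (not isolated) | Oc1cc(OCC=C(C)C)c(CC=C(C)C)c(-c2cc3c(O[Si](C(C)C)(C(C)C)C(C)C)cc(O)c(C(C)(C)C=C)c3o2)c1 | intermediate
17 | 3-(Bf*)-5-hydroxy-6-(2-methylbut-3-en-2-yl)-2-prenylcyclohexa-2,4-dien-1-one (racemic, not isolated) | O=C1C(CC=C(C)C)=C(c2cc3c(O[Si](C(C)C)(C(C)C)C(C)C)cc(O)c(C(C)(C)C=C)c3o2)C=C(O)C1C(C)(C)C=C | intermediate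
18 | 3-(Bf*)-5-hydroxy-2,4-diprenylcyclohexa-2,5-dien-1-one (racemic, not isolated) | O=C1C=C(O)C(CC=C(C)C)C(c2cc3c(O[Si](C(C)C)(C(C)C)C(C)C)cc(O)c(C(C)(C)C=C)c3o2)=C1CC=C(C)C | intermediate
19 | 5-[6-hydroxy-7-(2-methylbut-3-en-2-yl)-4-(triisopropylsilyloxy)benzofuran-2-yl]-4,6-diprenylbenzene-1,3-diol | C=CC(C)(C)c1c(O)cc(O[Si](C(C)C)(C(C)C)C(C)C)c2cc(-c3c(CC=C(C)C)c(O)cc(O)c3CC=C(C)C)oc12 | intermediate
20 | 2-[3,5-dihydroxy-2,6-diprenylphenyl]-7-(2-methylbut-3-en-2-yl)benzofuran-4,6-diol (achiral) | C=CC(C)(C)c1c(O)cc(O)c2cc(-c3c(CC=C(C)C)c(O)cc(O)c3CC=C(C)C)oc12 | target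

## Step count and least certain steps

Total step count: 7. Longest linear sequence: 6 (steps 1, 2, 3, 5, 6, 7).

**Step 6 (key step).**
- What may go wrong: enolisation of the ring-B ortho-dienones 14 and 17 may overtake the Cope shift, because the phenols that build up act as proton carriers. A C5 unit would then stay in its inverted form at an ortho carbon. Prolonged heating may also start an ene-type isomerisation, or ring closure of the 1,1-dimethylallyl group onto the neighbouring free C6 phenol.
- Fallback: it sets out from 7 and 10 and comes back at 19. It replaces the two-stage relay on ring B by direct ortho shifts of tertiary ethers. Compound 7 is acetylated (Ac2O, pyridine) to 5-bromo-1,3-phenylene diacetate F1, which is joined to 10 under the Negishi conditions of step 5 to give the coupled diacetate F2. Methanolysis (K2CO3, MeOH, 0 °C) frees the ring-B resorcinol F3 with the TIPS ether intact. Pd(0)-catalysed allylic etherification with tert-butyl 2-methylbut-3-en-2-yl carbonate (Pd(PPh3)4, THF, 0 °C) gives the bis(1,1-dimethylallyl) ether F4.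
- Why the fallback should help: tertiary ethers of this kind rearrange near 110–130 °C by a single ortho-Claisen shift that delivers the normal prenyl group directly. A meta-alkoxy group steers the shift to the carbon para to it, that is to C2' and C6'. This should give the ring-B diprenylresorcinol F5 with the ring-A prenyl ether untouched, and a second heating stage at 190–205 °C carries out the ring-A shift alone and gives 19.

**Step 1.**
- What may go wrong: loss of site selectivity between O6 and O4. The hydrogen bond from O4–H to a five-membered-ring ketone is weaker than in chromones, so double alkylation or alkylation at O4 could compete.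
- Fallback: it sets out from 1 and comes back at 3, and it moves the selectivity from bond formation to bond cleavage. Exhaustive alkylation with excess 2 and K2CO3 gives 4,6-bis(prenyloxy)benzofuran-3(2H)-one F6. MgBr2·OEt2 (toluene/Et2O, rt) then chelates the C3 carbonyl and O4, so only the peri allylic ether is activated and cleaved, leaving 3.

**Step 5.**
- What may go wrong: competing deprotonation by n-BuLi, either at the allylic OCH2 group (followed by Wittig rearrangement) or at C7–H between two oxygens. Either would lower the amount of 9.
- Fallback: it sets out from 6 and comes back at 11, and it avoids any strong base. Iridium-catalysed C–H borylation ([Ir(OMe)(cod)]2, dtbpy, B2pin2, MTBE, rt), which selects C2–H of benzofurans, gives the 2-(pinacolboryl)benzofuran F7. Suzuki–Miyaura coupling of F7 with 8 (SPhos–Pd catalyst, K3PO4, THF/H2O, 40 °C) gives 11.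

**Step 7.**
- What may go wrong: air oxidation of the electron-rich phenolate during release and purification, or ring closure of an ortho-allylphenol unit if the medium drifts from neutrality.
- Fallback: it sets out from 3 and comes back at 20, and it removes the protecting group from the plan altogether. Reduction of 3 with LiAlH4 and a mildly acidic work-up gives 6-(prenyloxy)benzofuran-4-ol F8. Double deprotonation (2 equiv n-BuLi), transmetalation with ZnCl2 and Negishi coupling with 8 give 2-[3,5-bis(prenyloxy)phenyl]-6-(prenyloxy)benzofuran-4-ol F9. The thermal cascade of step 6 applied to F9 gives 20 directly, with the C7/C5 choice then resting on the furan bond fixation alone.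

## Further compounds

F1 | step 6 | 5-bromo-1,3-phenylene diacetate | CC(=O)Oc1cc(Br)cc(OC(C)=O)c1
F2 | step 6 | 5-[6-(prenyloxy)-4-(triisopropylsilyloxy)benzofuran-2-yl]-1,3-phenylene diacetate | CC(=O)Oc1cc(OC(C)=O)cc(-c2cc3c(O[Si](C(C)C)(C(C)C)C(C)C)cc(OCC=C(C)C)cc3o2)c1
F3 | step 6 | 5-[6-(prenyloxy)-4-(triisopropylsilyloxy)benzofuran-2-yl]benzene-1,3-diol | Oc1cc(O)cc(-c2cc3c(O[Si](C(C)C)(C(C)C)C(C)C)cc(OCC=C(C)C)cc3o2)c1
F4 | step 6 | 2-[3,5-bis(2-methylbut-3-en-2-yloxy)phenyl]-6-(prenyloxy)-4-(triisopropylsilyloxy)benzofuran | C=CC(C)(C)Oc1cc(OC(C)(C)C=C)cc(-c2cc3c(O[Si](C(C)C)(C(C)C)C(C)C)cc(OCC=C(C)C)cc3o2)c1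
F5 | step 6 | 5-[6-(prenyloxy)-4-(triisopropylsilyloxy)benzofuran-2-yl]-4,6-diprenylbenzene-1,3-diol | CC(C)=CCOc1cc(O[Si](C(C)C)(C(C)C)C(C)C)c2cc(-c3c(CC=C(C)C)c(O)cc(O)c3CC=C(C)C)oc2c1
F6 | step 1 | 4,6-bis(prenyloxy)benzofuran-3(2H)-one | O=C1COc2cc(OCC=C(C)C)cc(OCC=C(C)C)c12
F7 | step 5 | 2-(4,4,5,5-tetramethyl-1,3,2-dioxaborolan-2-yl)-6-(prenyloxy)-4-(triisopropylsilyloxy)benzofuran | CC(C)=CCOc1cc(O[Si](C(C)C)(C(C)C)C(C)C)c2cc(B3OC(C)(C)C(C)(C)O3)oc2c1
F8 | step 7 | 6-(prenyloxy)benzofuran-4-ol | CC(C)=CCOc1cc(O)c2ccoc2c1
F9 | step 7 | 2-[3,5-bis(prenyloxy)phenyl]-6-(prenyloxy)benzofuran-4-ol | CC(C)=CCOc1cc(OCC=C(C)C)cc(-c2cc3c(O)cc(OCC=C(C)C)cc3o2)c1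
A1 | alternative 1 | 2-iodo-3,5-bis(methoxymethoxy)-6-(2-methylbut-3-en-2-yl)phenol | Oc1c(I)c(OCOC)cc(OCOC)c1C(C)(C)C=C
A2 | alternative 1 | 2-ethynyl-4,6-bis(methoxymethoxy)-1,3-diprenylbenzene | C#Cc1c(CC=C(C)C)c(OCOC)cc(OCOC)c1CC=C(C)C
A3 | alternative 1 | tetra-MOM ether of the target | C=CC(C)(C)c1c(OCOC)cc(OCOC)c2cc(-c3c(CC=C(C)C)c(OCOC)cc(OCOC)c3CC=C(C)C)oc12
A4 | alternative 2 | (E)-2-[2-(3,5-dihydroxy-2,6-diprenylphenyl)ethenyl]-4-(2-methylbut-3-en-2-yl)benzene-1,3,5-triol | C=CC(C)(C)c1c(O)cc(O)c(/C=C/c2c(CC=C(C)C)c(O)cc(O)c2CC=C(C)C)c1O
A5 | alternative 2 | 2-(3,5-dihydroxy-2,6-diprenylphenyl)-5-(2-methylbut-3-en-2-yl)benzofuran-4,6-diol | C=CC(C)(C)c1c(O)cc2oc(-c3c(CC=C(C)C)c(O)cc(O)c3CC=C(C)C)cc2c1O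
A6 | alternative 3 | 3-[4,6-bis(methoxymethoxy)-7-(2-methylbut-3-en-2-yl)benzofuran-2-yl]-2,4-diprenylcyclobut-2-en-1-one (racemic) | O=C1C(CC=C(C)C)=C(c2cc3c(OCOC)cc(OCOC)c(C(C)(C)C=C)c3o2)C1CC=C(C)C
A7 | alternative 3 | (triisopropylsilyloxy)acetylene | C#CO[Si](C(C)C)(C(C)C)C(C)C
A8 | alternative 3 | 3-[4,6-bis(methoxymethoxy)-7-(2-methylbut-3-en-2-yl)benzofuran-2-yl]-2,4-diprenyl-5-(triisopropylsilyloxy)phenol | C=CC(C)(C)c1c(OCOC)cc(OCOC)c2cc(-c3c(CC=C(C)C)c(O)cc(O[Si](C(C)C)(C(C)C)C(C)C)c3CC=C(C)C)oc12
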